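**Retrosynthetic overview**

1. Target 31 ⇐ its C16 silyl ether 30 ⇐ spiro-cyclopropyl keto ester 29, by one oxidative annulation that forms C8–C9 (ring C) and C20–O (δ-lactone) together.
2. 29 ⇐ Wittig union (C11=C12) of ring A lactol 11 with ring D phosphonium salt 24, then allylic oxidation/oxa-Michael (C3–O–C6 ether) and diimide reduction.
3. 11 ⇐ dienone 1: asymmetric conjugate addition sets C5; a cyclopropanation tethered through O–C6 sets C10 and C9. 24 ⇐ thioester/pyruvate aldol (C13, C16) and a lactone Claisen closure (ring D).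
4. Enabling feature: C10 is a quaternary spiro carbon carrying both C20H2 and C9H, so the lactone ring is O–C7–C8 plus C20–C10–C9, i.e. a β-keto ester (C8 carbon, C7 carbonyl oxygen) added across the C9–C20 bond of a C9/C10/C20 cyclopropane. C10 has no hydrogen (an alkyl–metal at C20 cannot β-eliminate) and C8 is a bridgehead of the bicyclo[3.2.1]octane.
5. Ring order: ring D and ring A (separately) → cyclopropane → oxolane (ether bridge) → ring C and δ-lactone together (key step).

Key step: step 19

Remark: locants are those of the ent-kaurane skeleton mapped on the target. Ring A: C1 ketone, C2, C3 ether CH, C4 CMe2, C5, C10 spiro. C6 ether CH2; C20 lactone CH2; C7 lactone C=O. Ring C: C8, C9, C11–C14. Ring D: C8, C14, C13, C16 carbinol (C17 methyl), C15 ketone.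
Remark: dienone 1 is treated as a purchasable building block. Centres left undefined in the SMILES (Mannich centre of 4, C1 and C11 of 11, C1 of 26, enolisable C8 of 22–29) are mixtures that converge later.

**Route**

Step 1
Reactants: 1 4,4-dimethylcyclohexa-2,5-dien-1-one; 2 (E)-(2-phenylethenyl)boronic acid
Product: 3 (5S)-4,4-dimethyl-5-[(E)-2-phenylethenyl]cyclohex-2-en-1-one
Conditions: [Rh(acac)(C2H4)2] (3 mol%), (S)-BINAP (3.3 mol%), dioxane/H2O 10:1, 90 °C
Reagents that add atoms: none
Why: Hayashi–Miyaura rhodium-catalysed asymmetric 1,4-addition of an alkenylboronic acid to a cyclic enone, in which the (S)-BINAP complex should select the β-carbon face as in the cyclohexenone model, which corresponds to the (S)-configured C5, and stop at mono-addition.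

Step 2
Reactants: 3 (5S)-4,4-dimethyl-5-[(E)-2-phenylethenyl]cyclohex-2-en-1-one
Product: 4 Mannich base 6-[(dimethylamino)methyl]-4,4-dimethyl-5-[(E)-2-phenylethenyl]cyclohex-2-en-1-one (C5 as in 3; both epimers at C6)
Conditions: LiN(iPr)2, THF, −78 °C; then [Me2N=CH2]I, −78 to 0 °C
Reagents that add atoms: N,N-dimethylmethyleneiminium iodide (Eschenmoser's salt), C=[N+](C)C.[I-]
Why: Kinetic α′-deprotonation (the γ-position is quaternary, so only the cross-conjugated enolate at C10 can form) followed by Mannich alkylation; the new centre is erased in step 3.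

Step 3
Reactants: 4 Mannich base
Product: 6 (5S)-4,4-dimethyl-6-methylidene-5-[(E)-2-phenylethenyl]cyclohex-2-en-1-one, via methiodide 5 (not isolated)
Conditions: MeI, CH2Cl2, rt; then aq. NaHCO3, rt
Reagents that add atoms: none
Why: Exhaustive N-methylation and E1cB (Hofmann-type) loss of trimethylamine from the β-ammonio ketone should unveil the exocyclic methylene C10=C20, the weak base being chosen so that the double bond does not migrate into the ring through C5.

Step 4
Reactants: 6 (5S)-4,4-dimethyl-6-methylidene-5-[(E)-2-phenylethenyl]cyclohex-2-en-1-one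
Product: 8 (5S)-5-(hydroxymethyl)-4,4-dimethyl-6-methylidenecyclohex-2-en-1-one, via aldehyde 7 (not isolated)
Conditions: O3, CH2Cl2/MeOH, −78 °C (Sudan Red 7B end point); Me2S; then NaBH(OAc)3 (3 equiv), AcOH, 0 °C
Reagents that add atoms: ozone, [O-][O+]=O
Why: Chemoselective ozonolysis of the electron-rich styryl alkene beside two electron-poor enone C=C bonds, then aldehyde-selective reduction with a non-basic hydride that spares the dienone and avoids enolisation of the doubly activated aldehyde 7; C5 is untouched.

Step 5
Reactants: 8 (5S)-5-(hydroxymethyl)-4,4-dimethyl-6-methylidenecyclohex-2-en-1-one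
Product: 9 [(1S)-6,6-dimethyl-2-methylidene-3-oxocyclohex-4-en-1-yl]methyl bromoacetate
Conditions: BrCH2COBr, 2,6-lutidine, CH2Cl2, −40 °C
Reagents that add atoms: bromoacetyl bromide, BrCC(Br)=O
Why: Low-temperature O-acylation of the primary alcohol with an acid bromide (faster than oxa-Michael addition to either enone) places the future C9–C11 unit on a tether through O–C6.

Step 6
Reactants: 9 [(1S)-6,6-dimethyl-2-methylidene-3-oxocyclohex-4-en-1-yl]methyl bromoacetate
Product: 10 spiro-cyclopropane δ-lactone enone (cyclopropane C9–C10–C20 spiro at C10 of ring A; lactone carbonyl C11 on C9 esterified by O–C6; C9 cis to C6; C11 cis to C5)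
Conditions: DABCO (20 mol%), Cs2CO3, MeCN (0.01 M), 60 °C
Reagents that add atoms: none
Why: Ammonium-ylide cyclopropanation (Michael-initiated ring closure) in which the ester-stabilised ylide adds to the unhindered exocyclic terminus C20 and the C10 enolate closes the three-membered ring on C9 with loss of DABCO; delivery of C9 through the O–C6 tether forces a cis-fused lactone, which fixes C9 cis to C6 at C10 and C11 cis to C5 at C9.

Step 7
Reactants: 10 spiro-cyclopropane δ-lactone enone
Product: 11 lactol allylic alcohol (C11 lactol O–C6; C1 carbinol next to C2=C3; cyclopropane intact)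
Conditions: iBu2AlH (3.2 equiv), CH2Cl2, −78 °C; aq. KNaC4H4O6
Reagents that add atoms: none
Why: Low-temperature aluminium hydride reduction takes the δ-lactone to the lactol and the enone carbonyl to the allylic alcohol (1,2-reduction); both new carbinol centres are mixtures that are erased in steps 16 and 17.

Step 8
Reactants: 12 5-tert-butoxy-5-oxopentanoic acid; 13 ethanethiol
Product: 14 tert-butyl 5-(ethylsulfanyl)-5-oxopentanoate
Conditions: DCC, DMAP (cat.), CH2Cl2, 0 °C to rt
Reagents that add atoms: none
Why: Steglich thioesterification of the free acid; no stereocentre is involved.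

Step 9
Reactants: 14 tert-butyl 5-(ethylsulfanyl)-5-oxopentanoate
Product: 15 tert-butyl (Z)-5-(ethylsulfanyl)-5-[(trimethylsilyl)oxy]pent-4-enoate
Conditions: LiN(iPr)2, Me3SiCl (internal quench), THF, −78 °C
Reagents that add atoms: chlorotrimethylsilane, C[Si](C)(C)Cl
Why: Kinetic enolisation of the more acidic thioester in preference to the tert-butyl ester with in situ O-silylation gives the silyl ketene thioacetal, whose double-bond geometry does not matter in step 10.

Step 10
Reactants: 15 tert-butyl (Z)-5-(ethylsulfanyl)-5-[(trimethylsilyl)oxy]pent-4-enoate; 16 methyl pyruvate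
Product: 18 6-tert-butyl 1-methyl (2R,3R)-3-[(ethylsulfanyl)carbonyl]-2-hydroxy-2-methylhexanedioate, via trimethylsilyl ether 17 (not isolated)
Conditions: Cu(OTf)2 (10 mol%), (R,R)-tBu-box (11 mol%), THF, −78 °C; then 1 M HCl
Reagents that add atoms: none
Why: Copper–bis(oxazoline)-catalysed Mukaiyama aldol addition to a pyruvate held as a square-planar chelate on divalent copper, where the (R,R)-ligand (antipode of the one giving the (S)-carbinol in the acetate model) should set the (R)-carbinol C16 and the open transition state the syn-related C13 for either enolsilane geometry.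

Step 11
Reactants: 18 6-tert-butyl 1-methyl (2R,3R)-3-[(ethylsulfanyl)carbonyl]-2-hydroxy-2-methylhexanedioate
Product: 19 6-tert-butyl 1-methyl (2R,3R)-2-{[tert-butyl(dimethyl)silyl]oxy}-3-[(ethylsulfanyl)carbonyl]-2-methylhexanedioate
Conditions: TBSOTf, 2,6-lutidine, CH2Cl2, 0 °C to rt
Reagents that add atoms: tert-butyldimethylsilyl triflate, CC(C)(C)[Si](C)(C)OS(=O)(=O)C(F)(F)F
Why: Silylation of the tertiary alcohol with a silyl triflate blocks retro-aldol cleavage in the basic steps that follow; no stereocentre changes.

Step 12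
Reactants: 19 silyl ether thioester
Product: 21 tert-butyl 3-[(3S,4R)-4-{[tert-butyl(dimethyl)silyl]oxy}-4-methyl-5-oxooxolan-3-yl]propanoate, via hydroxy diester 20 (not isolated)
Conditions: NaBH4, EtOH/THF, 0 °C to rt; then PPTS (cat.), toluene, 60 °C
Reagents that add atoms: none
Why: Borohydride reduces the activated thioester but not the tert-butyl or the hindered methyl ester, and the primary alcohol 20 lactonises onto the methyl ester to the γ-lactone, which masks both the C12 hydroxyl and the C15 acyl group; stereocentres are untouched.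

Step 13
Reactants: 21 γ-lactone tert-butyl ester
Product: 22 tert-butyl (3R,4S)-3-{[tert-butyl(dimethyl)silyl]oxy}-4-(hydroxymethyl)-3-methyl-2-oxocyclopentane-1-carboxylate
Conditions: KOtBu (2 equiv), THF, 0 °C to rt; aq. NH4Cl
Reagents that add atoms: none
Why: Intramolecular Claisen (Dieckmann-type) condensation in which the tert-butyl ester enolate at C8 (the only enolisable position) attacks the lactone carbonyl C15 (5-exo-trig) and the C12 alkoxide is expelled, driven by deprotonation of the β-keto ester; C8 is epimerisable and C13/C16 are unaffected.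

Step 14
Reactants: 22 hydroxymethyl β-keto ester
Product: 23 tert-butyl (3R,4R)-3-{[tert-butyl(dimethyl)silyl]oxy}-4-(iodomethyl)-3-methyl-2-oxocyclopentane-1-carboxylate
Conditions: I2, PPh3 (slight excess over I2), imidazole, CH2Cl2, 0 °C
Reagents that add atoms: iodine, II
Why: Appel-type iodination of the primary alcohol, with the phosphine kept in excess so that the β-keto ester enol is not iodinated.

Step 15
Reactants: 23 iodomethyl β-keto ester
Product: 24 {[(1R,2R)-2-{[tert-butyl(dimethyl)silyl]oxy}-4-(tert-butoxycarbonyl)-2-methyl-3-oxocyclopentyl]methyl}triphenylphosphonium iodide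
Conditions: PPh3, MeCN, 80 °C
Reagents that add atoms: triphenylphosphine, c1ccc(cc1)P(c1ccccc1)c1ccccc1
Why: SN2 quaternisation of triphenylphosphine by the primary iodide; no stereocentre is involved.

Step 16
Reactants: 11 lactol allylic alcohol; 24 phosphonium iodide
Product: 26 seco-diol Z-alkene (ring A cyclohex-2-en-1-ol with C5–CH2OH and C10 spiro-cyclopropane; C9 linked by C11=C12 to C13 of the ring D β-keto ester), via ylide 25 (not isolated)
Conditions: 24, KN(SiMe3)2 (2 equiv per 24), THF, −78 to 0 °C; then 11 pre-treated with KN(SiMe3)2 (2 equiv), −78 °C to rt; aq. NH4Cl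
Reagents that add atoms: none
Why: Wittig olefination of a lactol, in which one equivalent of base stores the β-keto ester as its enolate and the second forms the non-stabilised ylide that traps the ring-opened hydroxy aldehyde, joining the halves and releasing the C6 hydroxyl; no stereocentre is created and the alkene geometry is erased in step 18.

Step 17
Reactants: 26 seco-diol Z-alkene
Product: 28 6-oxabicyclo[3.2.1]octanone Z-alkene (C1 ketone; C3–O–C6 ether; otherwise as 26), via enone 27 (not isolated)
Conditions: MnO2, CH2Cl2, rt; filter; then DBU, CH2Cl2, 0 °C to rt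
Reagents that add atoms: none
Why: MnO2 oxidises only the allylic C1 alcohol and the C6 hydroxyl then adds to C3 of the enone by 5-exo-trig oxa-Michael addition, the C3 configuration being dictated by the tether (oxygen can reach C3 only on the face syn to C6).

Step 18
Reactants: 28 6-oxabicyclo[3.2.1]octanone Z-alkene
Product: 29 spiro-cyclopropyl keto ester (as 28 with C11–C12 saturated)
Conditions: 2-nitrobenzenesulfonyl hydrazide, Et3N, CH2Cl2, rt
Reagents that add atoms: none
Why: Diimide reduction transfers H2 in a concerted syn fashion to the unpolarised disubstituted alkene and leaves the ketones, the β-keto ester and the cyclopropane untouched, whereas heterogeneous hydrogenation would endanger the vinylcyclopropane.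

Step 19
Reactants: 29 spiro-cyclopropyl keto ester
Product: 30 C16 tert-butyldimethylsilyl ether of the target
Conditions: Pd(OAc)2 (10 mol%), 1-fluoro-2,4,6-trimethylpyridinium triflate (1.5 equiv), ClCH2CH2Cl (0.02 M), 60 °C
Reagents that add atoms: none
Why: Proposed new method: an oxidative formal [3+3] annulation of the β-keto ester (C8 and the C7 carbonyl oxygen) across the C9–C20 σ-bond of the spiro-cyclopropane, reasoned as follows: divalent palladium, held by the C1 ketone, attacks the least hindered cyclopropane carbon C20 while the enol carbon C8 attacks C9 from the rear, giving a neopentyl-type alkylpalladium at C20 that has no β-hydrogen; the N-fluoropyridinium salt oxidises it to tetravalent palladium, and SN2-type C–O reductive elimination by the tert-butyl ester carbonyl oxygen releases 2-methylpropene and divalent palladium. The closest known reaction types are the palladium-catalysed hydroalkylation of unactivated alkenes by β-dicarbonyl enols, ligand-directed palladium/oxidant ring opening of cyclopropanes, carbonyl- or oxime-directed β-C–H acyloxylation of neopentyl positions through the same five-membered C,O-palladacycle, and electrophilic mercury or platinum cleavage of cyclopropanes with inversion at the carbon attacked by the nucleophile. Ring C closes by 6-exo-tet C-alkylation at C9 and the δ-lactone by 6-exo-tet O-alkylation at C20. C9 is set by inversion of the cyclopropane carbon fixed in step 6, C8 by the bicyclo[3.2.1]octane geometry (the C13 tether lets the enol bond only on the face that carries the side chain), and C10 is not touched. The step needs cleavage of the distal C9–C20 bond and not of the ketone-activated C9–C10 bond (homo-Michael opening): no strong Lewis or Brønsted acid is present, C10 is α to the ketone and cannot carry positive charge (so the nucleophile goes to C9 and the metal to C20), both closures are six-membered, and the bystanding fluorine oxidant leaves no competing oxygen nucleophile for C20.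

Step 20
Reactants: 30 C16 tert-butyldimethylsilyl ether of the target
Product: 31 target CNP0538153.1
Conditions: HF·pyridine, pyridine/THF, 0 °C to rt
Reagents that add atoms: none
Why: Buffered fluoride cleavage of the tertiary silyl ether under non-basic conditions that tolerate the lactone and the α-ketol; no stereocentre is affected.

**Compound list**

1 | 4,4-dimethylcyclohexa-2,5-dien-1-one | CC1(C)C=CC(=O)C=C1 | starting material
2 | (E)-(2-phenylethenyl)boronic acid | OB(O)/C=C/c1ccccc1 | starting material
3 | (5S)-4,4-dimethyl-5-[(E)-2-phenylethenyl]cyclohex-2-en-1-one | CC1(C)C=CC(=O)C[C@H]1/C=C/c1ccccc1 | intermediate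
4 | Mannich base, 6-[(dimethylamino)methyl] derivative of 3 (both epimers at C6) | CC1(C)C=CC(=O)C(CN(C)C)[C@H]1/C=C/c1ccccc1 | intermediate
5 | N-methyl quaternary ammonium iodide of 4 | CC1(C)C=CC(=O)C(C[N+](C)(C)C)[C@H]1/C=C/c1ccccc1.[I-] | intermediate (not isolated)
6 | (5S)-4,4-dimethyl-6-methylidene-5-[(E)-2-phenylethenyl]cyclohex-2-en-1-one | CC1(C)C=CC(=O)C(=C)[C@H]1/C=C/c1ccccc1 | intermediate
7 | (1S)-6,6-dimethyl-2-methylidene-3-oxocyclohex-4-ene-1-carbaldehyde | CC1(C)C=CC(=O)C(=C)[C@H]1C=O | intermediate (not isolated)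
8 | (5S)-5-(hydroxymethyl)-4,4-dimethyl-6-methylidenecyclohex-2-en-1-one | CC1(C)C=CC(=O)C(=C)[C@H]1CO | intermediate
9 | [(1S)-6,6-dimethyl-2-methylidene-3-oxocyclohex-4-en-1-yl]methyl bromoacetate | CC1(C)C=CC(=O)C(=C)[C@H]1COC(=O)CBr | intermediate
10 | spiro-cyclopropane δ-lactone enone (C9 cis to C6, C11 cis to C5) | CC1(C)C=CC(=O)[C@]2(C[C@@H]2C(=O)OC3)[C@H]13 | intermediate
11 | lactol allylic alcohol from 10 (C1 and C11 carbinols as mixtures) | CC1(C)C=CC(O)[C@]2(C[C@@H]2C(O)OC3)[C@H]13 | intermediate
12 | 5-tert-butoxy-5-oxopentanoic acid | CC(C)(C)OC(=O)CCCC(=O)O | starting material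
13 | ethanethiol | CCS | starting material
14 | tert-butyl 5-(ethylsulfanyl)-5-oxopentanoate | CCSC(=O)CCCC(=O)OC(C)(C)C | intermediate
15 | tert-butyl (Z)-5-(ethylsulfanyl)-5-[(trimethylsilyl)oxy]pent-4-enoate | CCS/C(O[Si](C)(C)C)=C\CCC(=O)OC(C)(C)C | intermediate
16 | methyl pyruvate | CC(=O)C(=O)OC | starting material
17 | trimethylsilyl ether of 18 | COC(=O)[C@](C)(O[Si](C)(C)C)[C@@H](CCC(=O)OC(C)(C)C)C(=O)SCC | intermediate (not isolated)
18 | 6-tert-butyl 1-methyl (2R,3R)-3-[(ethylsulfanyl)carbonyl]-2-hydroxy-2-methylhexanedioate | COC(=O)[C@](C)(O)[C@@H](CCC(=O)OC(C)(C)C)C(=O)SCC | intermediate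
19 | 6-tert-butyl 1-methyl (2R,3R)-2-{[tert-butyl(dimethyl)silyl]oxy}-3-[(ethylsulfanyl)carbonyl]-2-methylhexanedioate | COC(=O)[C@](C)(O[Si](C)(C)C(C)(C)C)[C@@H](CCC(=O)OC(C)(C)C)C(=O)SCC | intermediate
20 | 6-tert-butyl 1-methyl (2R,3S)-2-{[tert-butyl(dimethyl)silyl]oxy}-3-(hydroxymethyl)-2-methylhexanedioate | COC(=O)[C@](C)(O[Si](C)(C)C(C)(C)C)[C@@H](CCC(=O)OC(C)(C)C)CO | intermediate (not isolated)
21 | tert-butyl 3-[(3S,4R)-4-{[tert-butyl(dimethyl)silyl]oxy}-4-methyl-5-oxooxolan-3-yl]propanoate | O=C1OC[C@H](CCC(=O)OC(C)(C)C)[C@@]1(C)O[Si](C)(C)C(C)(C)C | intermediate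
22 | tert-butyl (3R,4S)-3-{[tert-butyl(dimethyl)silyl]oxy}-4-(hydroxymethyl)-3-methyl-2-oxocyclopentane-1-carboxylate (C1 epimers/enol) | OC[C@@H]1CC(C(=O)OC(C)(C)C)C(=O)[C@]1(C)O[Si](C)(C)C(C)(C)C | intermediate
23 | tert-butyl (3R,4R)-3-{[tert-butyl(dimethyl)silyl]oxy}-4-(iodomethyl)-3-methyl-2-oxocyclopentane-1-carboxylate | IC[C@@H]1CC(C(=O)OC(C)(C)C)C(=O)[C@]1(C)O[Si](C)(C)C(C)(C)C | intermediate
24 | triphenylphosphonium iodide derived from 23 | c1ccccc1[P+](c1ccccc1)(c1ccccc1)C[C@@H]1CC(C(=O)OC(C)(C)C)C(=O)[C@]1(C)O[Si](C)(C)C(C)(C)C.[I-] | intermediate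
25 | phosphonium ylide of 24 as its potassium β-keto ester enolate | [K+].[O-]C1=C(C(=O)OC(C)(C)C)C[C@@H](C=P(c2ccccc2)(c2ccccc2)c2ccccc2)[C@@]1(C)O[Si](C)(C)C(C)(C)C | intermediate (not isolated)
26 | seco-diol Z-alkene (ring A dienyl carbinol with C5–CH2OH, spiro-cyclopropane, ring D β-keto ester) | CC1(C)C=CC(O)[C@]2(C[C@@H]2/C=C\[C@@H]3CC(C(=O)OC(C)(C)C)C(=O)[C@]3(C)O[Si](C)(C)C(C)(C)C)[C@H]1CO | intermediate
27 | C1 enone of 26 | CC1(C)C=CC(=O)[C@]2(C[C@@H]2/C=C\[C@@H]3CC(C(=O)OC(C)(C)C)C(=O)[C@]3(C)O[Si](C)(C)C(C)(C)C)[C@H]1CO | intermediate (not isolated)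
28 | 6-oxabicyclo[3.2.1]octanone Z-alkene (C3–O–C6 ether closed) | CC1(C)[C@@H]2CC(=O)[C@]3(C[C@@H]3/C=C\[C@@H]4CC(C(=O)OC(C)(C)C)C(=O)[C@]4(C)O[Si](C)(C)C(C)(C)C)[C@H]1CO2 | intermediate
29 | spiro-cyclopropyl keto ester (key-step precursor) | CC1(C)[C@@H]2CC(=O)[C@]3(C[C@@H]3CC[C@@H]4CC(C(=O)OC(C)(C)C)C(=O)[C@]4(C)O[Si](C)(C)C(C)(C)C)[C@H]1CO2 | intermediate
30 | C16 tert-butyldimethylsilyl ether of the target | CC1(C)[C@@H]2CC(=O)[C@]3(COC(=O)[C@@]45C[C@@H](CC[C@H]43)[C@@](C)(O[Si](C)(C)C(C)(C)C)C5=O)[C@H]1CO2 | intermediate
31 | CNP0538153.1 | CC1(C)[C@@H]2CC(=O)[C@]3(COC(=O)[C@@]45C[C@@H](CC[C@H]43)[C@@](C)(O)C5=O)[C@H]1CO2 | target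

**Step count and risks**

Total step count: 20 steps.

Longest linear sequence: 13 steps.

The longest chain is the ring D arm, from the glutaric half-ester to the phosphonium salt, followed by the union and the end-game; the ring A arm is one step shorter.

Steps most likely to fail:

1. Step 19 (Proposed new method). The cyclopropane may resist palladation because of the adjacent ketone, it may open in the homo-Michael sense (C9–C10 cleavage), or the alkylpalladium may be protonated before it is oxidised. Fallback, from 29 and rejoining at 30: the event is split into a stoichiometric mercuration and a separate lactonisation, each an established reaction type. Hg(OTf)2 (MeCN, 0 °C; NaCl work-up) should open the cyclopropane electrophilically with the enol carbon as internal nucleophile (inversion at C9) to give the neopentyl alkylmercury chloride F1. Iododemercuration (I2, CH2Cl2) gives the neopentyl iodide F2. The tert-butyl ester is cleaved with TMSOTf/2,6-lutidine (aqueous work-up) to the iodo β-keto acid F3, which cannot decarboxylate because C8 is now a bridgehead. Cs2CO3 in DMF at 60 °C then closes the lactone by intramolecular SN2 displacement to give 30.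

2. Step 6. The tethered ylide must close a seven-membered ring in the Michael step, so oligomerisation may compete, and the base may move the exocyclic double bond into the ring with loss of the C5 stereocentre. Fallback, from 9 and rejoining at 11: a rhodium carbenoid on a non-enolisable substrate replaces the ylide. Luche reduction (NaBH4, CeCl3·7H2O, MeOH, −78 °C) gives the dienol bromoacetate F4. N,N′-ditosylhydrazine/DBU (THF, 0 °C) converts it into the dienol diazoacetate F5. Rh2(OAc)4 (1 mol%, CH2Cl2, slow addition) should cyclopropanate the now electron-rich exocyclic alkene intramolecularly to the cyclopropane lactone alcohol F6. iBu2AlH (−78 °C) reduces the lactone to lactol 11.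

3. Step 16. Proton transfer between the lactolate, the enolate and the ylide, together with slow addition to the hindered cyclopropanecarbaldehyde, may lead to low conversion and decomposition of the doubly deprotonated partner. Fallback, from 19 and rejoining at 26: ring D closure is postponed until after the union. Reduction of 19 as in step 12, with the crude hydroxy diester 20 iodinated at once (I2, PPh3, imidazole), gives the iodo diester F7. PPh3 (MeCN, 80 °C) gives the acyclic phosphonium iodide F8, whose ylide (one equivalent of KN(SiMe3)2; no acidic β-keto ester present) is condensed with the lactolate of 11 to the acyclic diester Z-alkene F9. Dieckmann cyclisation (KOtBu in excess, THF) then closes ring D to give 26.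

**Further compounds**

F1 | step 19 | alkylmercury chloride (ring C closed, C20–HgCl, C8 quaternary tert-butyl ester) | CC1(C)[C@@H]2CC(=O)[C@]([C@@H]3CC[C@@H]4C[C@@]3(C(=O)OC(C)(C)C)C(=O)[C@]4(C)O[Si](C)(C)C(C)(C)C)(C[Hg]Cl)[C@H]1CO2
F2 | step 19 | neopentyl iodide corresponding to F1 | CC1(C)[C@@H]2CC(=O)[C@]([C@@H]3CC[C@@H]4C[C@@]3(C(=O)OC(C)(C)C)C(=O)[C@]4(C)O[Si](C)(C)C(C)(C)C)(CI)[C@H]1CO2
F3 | step 19 | iodo β-keto acid from F2 | CC1(C)[C@@H]2CC(=O)[C@]([C@@H]3CC[C@@H]4C[C@@]3(C(=O)O)C(=O)[C@]4(C)O[Si](C)(C)C(C)(C)C)(CI)[C@H]1CO2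
F4 | step 6 | dienol bromoacetate (C1 alcohol of 9, both epimers) | CC1(C)C=CC(O)C(=C)[C@H]1COC(=O)CBr
F5 | step 6 | dienol diazoacetate | CC1(C)C=CC(O)C(=C)[C@H]1COC(=O)C=[N+]=[N-]
F6 | step 6 | cyclopropane lactone alcohol (C1 alcohol of 10) | CC1(C)C=CC(O)[C@]2(C[C@@H]2C(=O)OC3)[C@H]13
F7 | step 16 | 6-tert-butyl 1-methyl 2-{[tert-butyl(dimethyl)silyl]oxy}-3-(iodomethyl)-2-methylhexanedioate (configuration as in 19) | COC(=O)[C@](C)(O[Si](C)(C)C(C)(C)C)[C@@H](CCC(=O)OC(C)(C)C)CI
F8 | step 16 | triphenylphosphonium iodide of F7 | COC(=O)[C@](C)(O[Si](C)(C)C(C)(C)C)[C@@H](CCC(=O)OC(C)(C)C)C[P+](c1ccccc1)(c1ccccc1)c1ccccc1.[I-]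
F9 | step 16 | acyclic diester Z-alkene (ring A diol of 26 joined to the open diester) | CC1(C)C=CC(O)[C@]2(C[C@@H]2/C=C\[C@H](CCC(=O)OC(C)(C)C)[C@@](C)(O[Si](C)(C)C(C)(C)C)C(=O)OC)[C@H]1CO
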